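**Strategy**

The oxolane is disconnected across C3–C4, the only ring bond remote from both C–O stereocentres: cutting it turns C2 and C5 into the allylic carbons of an acyclic bis(allylic) ether. The route exploits this pseudo-C2-symmetric trans-2,5-disubstituted oxolane (O1, C2–C5): C5 is taken from (S)-benzyl glycidyl ether and C2 is set by iridium-catalysed allylic etherification, so the ring closure itself creates no stereocentre. Ring-closing metathesis then forms C3=C4 and the five-membered ring in one operation; hydrogenation saturates it and unmasks the C5 hydroxymethyl group, which becomes the terminal alkyne for a final Sonogashira coupling with a bromo iodo diene.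

Key step: step 6

Assumption (remark on the chemistry): in step 5 the (Sa,S,S) enantiomer of the phosphoramidite is taken to give the (R) configuration at the new C–O centre of an alkyl-substituted allyl unit. If the sense of induction is the opposite, the antipodal ligand is used and nothing else changes.

**Route**

Step 1
Reactants: 1 methyl hex-5-enoate; 2 (E)-but-2-enal (crotonaldehyde)
Product: 3 methyl (E)-7-oxohept-5-enoate
Conditions: 2 (5 equiv), second-generation Hoveyda–Grubbs catalyst RuCl2(H2IMes)(=CH-C6H4-2-OiPr) (2 mol %), CH2Cl2, 40 °C
Reagents that add atoms: none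
Why: Olefin cross-metathesis of a terminal alkene with an excess of an electron-poor enal partner should give the E-enal selectively with loss of propene, the ester being inert.

Step 2
Reactants: 3 methyl (E)-7-oxohept-5-enoate
Product: 4 methyl (E)-7-hydroxyhept-5-enoate
Conditions: NaBH4, CeCl3·7H2O, MeOH, −20 °C
Reagents that add atoms: none
Why: Luche reduction should reduce the enal carbonyl 1,2-selectively and leave the methyl ester and the E-alkene untouched.

Step 3
Reactants: 4 methyl (E)-7-hydroxyhept-5-enoate
Product: 5 methyl (E)-7-[(tert-butoxycarbonyl)oxy]hept-5-enoate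
Conditions: Boc2O, DMAP (cat.), CH2Cl2, 0 °C to rt
Reagents that add atoms: di-tert-butyl dicarbonate, CC(C)(C)OC(=O)OC(=O)OC(C)(C)C
Why: DMAP-catalysed acylation of the primary allylic alcohol should give the tert-butyl carbonate needed as leaving group for the allylic substitution, without touching the ester.

Step 4
Reactants: 6 (S)-benzyl glycidyl ether
Product: 7 (2S)-1-(benzyloxy)but-3-en-2-ol
Conditions: Me3S+ I− (3 equiv), n-BuLi, THF, −10 °C to rt
Reagents that add atoms: trimethylsulfonium iodide, C[S+](C)C.[I-]
Why: Excess dimethylsulfonium methylide opens the terminal epoxide at CH2 and the sulfonium betaine eliminates dimethyl sulfide (one-carbon homologation of an epoxide to an allylic alcohol), so the C–O stereocentre of 6 is carried over unchanged as (S).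

Step 5
Reactants: 7 (2S)-1-(benzyloxy)but-3-en-2-ol; 5 methyl (E)-7-[(tert-butoxycarbonyl)oxy]hept-5-enoate
Product: 9 methyl (5R)-5-{[(2S)-1-(benzyloxy)but-3-en-2-yl]oxy}hept-6-enoate, via copper alkoxide 8 (not isolated)
Conditions: 7 (1.5 equiv), n-BuLi then CuI, THF, 0 °C to rt; then 5, [Ir(cod)Cl]2 (2 mol %), (Sa,S,S)-O,O'-(1,1'-binaphthyl-2,2'-diyl)-N,N-bis(1-phenylethyl)phosphoramidite (4 mol %), THF, rt
Reagents that add atoms: CuI, [Cu+].[I-] (copper of the non-isolated alkoxide 8 only)
Why: Iridium-catalysed asymmetric allylic etherification with a soft copper alkoxide attacks the substituted allyl terminus to give the branched ether, the new (R) C–O stereocentre being set by the ligand (catalyst control) while the (S) centre of the alkoxide is untouched and the weakly basic copper alkoxide spares the methyl ester.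

Step 6
Reactants: 9 methyl (5R)-5-{[(2S)-1-(benzyloxy)but-3-en-2-yl]oxy}hept-6-enoate
Product: 10 methyl 4-[(2R,5S)-5-[(benzyloxy)methyl]-2,5-dihydrofuran-2-yl]butanoate
Conditions: second-generation Grubbs catalyst RuCl2(=CHPh)(H2IMes)(PCy3) (3 mol %), 1,4-benzoquinone (10 mol %), CH2Cl2 (0.01 M), 40 °C
Reagents that add atoms: none
Why: The ruthenium benzylidene engages one terminal vinyl group and the resulting alkylidene closes onto the other through a ruthenacyclobutane, whose cycloreversion expels ethylene and forms the C3=C4 bond (saturated to the C3–C4 single bond in step 7). The closest known reaction type is the ring-closing metathesis of bis(allylic) ethers to 2,5-dihydrofurans. The five-membered oxacycle is closed by intramolecular [2+2] cycloaddition/cycloreversion between two monosubstituted alkenes tethered through O1, driven by loss of ethylene. No stereocentre is formed: C2 (R) and C5 (S) were set in steps 5 and 4 and are not among the reacting carbons, so the trans relationship is carried through unchanged. The step needs ring closure over oligomerisation and no migration of the double bond to the 2,3-dihydrofuran, which the favoured five-membered ring size, high dilution and 1,4-benzoquinone as scavenger of ruthenium hydrides should secure. The ester and the benzyl ether are inert to the catalyst.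

Step 7
Reactants: 10 methyl 4-[(2R,5S)-5-[(benzyloxy)methyl]-2,5-dihydrofuran-2-yl]butanoate
Product: 11 methyl 4-[(2R,5S)-5-(hydroxymethyl)oxolan-2-yl]butanoate
Conditions: H2 (1 atm), 10% Pd/C, EtOAc–MeOH, rt
Reagents that add atoms: none
Why: Heterogeneous hydrogenation should saturate the cis ring alkene and hydrogenolyse the benzyl ether in the same operation, creating no stereocentre and leaving C2 and C5 as set.

Step 8
Reactants: 11 methyl 4-[(2R,5S)-5-(hydroxymethyl)oxolan-2-yl]butanoate
Product: 12 methyl 4-[(2R,5S)-5-formyloxolan-2-yl]butanoate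
Conditions: Dess–Martin periodinane, CH2Cl2, 0 °C to rt
Reagents that add atoms: none
Why: Dess–Martin oxidation of the primary alcohol under near-neutral conditions should stop at the α-alkoxy aldehyde without epimerising C5, the ester being inert.

Step 9
Reactants: 12 methyl 4-[(2R,5S)-5-formyloxolan-2-yl]butanoate
Product: 13 methyl 4-[(2R,5S)-5-ethynyloxolan-2-yl]butanoate
Conditions: dimethyl (1-diazo-2-oxopropyl)phosphonate, K2CO3, MeOH, 0 °C to rt
Reagents that add atoms: Ohira–Bestmann reagent, dimethyl (1-diazo-2-oxopropyl)phosphonate, COP(=O)(OC)C(=[N+]=[N-])C(C)=O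
Why: Ohira–Bestmann (Seyferth–Gilbert) homologation converts the aldehyde into the terminal alkyne through a diazoalkene and alkylidene carbene under conditions mild enough to keep the C5 configuration, and the methyl ester is degenerate toward methoxide.

Step 10
Reactants: 14 deca-1,9-diyne
Product: 16 (E)-1-bromodec-1-en-9-yne, via alkenylzirconocene chloride 15 (not isolated)
Conditions: 14 (4 equiv), Cp2Zr(H)Cl (1 equiv), CH2Cl2, rt; then N-bromosuccinimide, 0 °C
Reagents that add atoms: Cp2Zr(H)Cl, [H][Zr](Cl)(C1C=CC=C1)C1C=CC=C1 (zirconium fragment of the non-isolated 15 only); N-bromosuccinimide, O=C1CCC(=O)N1Br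
Why: Hydrozirconation (syn addition, zirconium at the terminal carbon) of one alkyne of an excess of the symmetric diyne followed by bromodezirconation with retention should give the (E)-1-bromoalkene, the excess diyne limiting double addition.

Step 11
Reactants: 16 (E)-1-bromodec-1-en-9-yne
Product: 18 (1E,9E)-1-bromo-10-iododeca-1,9-diene, via alkenylzirconocene chloride 17 (not isolated)
Conditions: Cp2Zr(H)Cl (1.3 equiv), THF, rt; then I2, 0 °C
Reagents that add atoms: Cp2Zr(H)Cl, [H][Zr](Cl)(C1C=CC=C1)C1C=CC=C1 (zirconium fragment of the non-isolated 17 only); iodine, II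
Why: A second hydrozirconation of the remaining terminal alkyne and iodinolysis with retention should give the (E)-vinyl iodide, the disubstituted bromoalkene being unreactive toward Cp2Zr(H)Cl.

Step 12
Reactants: 13 methyl 4-[(2R,5S)-5-ethynyloxolan-2-yl]butanoate; 18 (1E,9E)-1-bromo-10-iododeca-1,9-diene
Product: 19 Mutafuran C, methyl 4-[(2R,5S)-5-[(3E,11E)-12-bromododeca-3,11-dien-1-yn-1-yl]oxolan-2-yl]butanoate
Conditions: Pd(PPh3)4 (5 mol %), CuI (10 mol %), Et3N, THF (degassed), rt
Reagents that add atoms: none
Why: Sonogashira coupling, in which zerovalent palladium inserts into the C–I bond far faster than into the C–Br bond at room temperature, so the copper acetylide of 13 should couple at the iodo terminus only, with retention of both E geometries and without touching the stereocentres.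

**Compound list**

1 | methyl hex-5-enoate | COC(=O)CCCC=C | starting material
2 | (E)-but-2-enal (crotonaldehyde) | C/C=C/C=O | starting material
3 | methyl (E)-7-oxohept-5-enoate | COC(=O)CCC/C=C/C=O | intermediate
4 | methyl (E)-7-hydroxyhept-5-enoate | COC(=O)CCC/C=C/CO | intermediate
5 | methyl (E)-7-[(tert-butoxycarbonyl)oxy]hept-5-enoate | COC(=O)CCC/C=C/COC(=O)OC(C)(C)C | intermediate
6 | (S)-benzyl glycidyl ether, (2S)-2-[(benzyloxy)methyl]oxirane | C(OCc1ccccc1)[C@@H]1CO1 | starting material
7 | (2S)-1-(benzyloxy)but-3-en-2-ol | C=C[C@H](O)COCc1ccccc1 | intermediate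
8 | copper alkoxide of 7 | C=C[C@H](O[Cu])COCc1ccccc1 | intermediate (not isolated)
9 | methyl (5R)-5-{[(2S)-1-(benzyloxy)but-3-en-2-yl]oxy}hept-6-enoate | COC(=O)CCC[C@H](C=C)O[C@@H](C=C)COCc1ccccc1 | intermediate
10 | methyl 4-[(2R,5S)-5-[(benzyloxy)methyl]-2,5-dihydrofuran-2-yl]butanoate | COC(=O)CCC[C@@H]1C=C[C@@H](COCc2ccccc2)O1 | intermediate
11 | methyl 4-[(2R,5S)-5-(hydroxymethyl)oxolan-2-yl]butanoate | COC(=O)CCC[C@@H]1CC[C@@H](CO)O1 | intermediate
12 | methyl 4-[(2R,5S)-5-formyloxolan-2-yl]butanoate | COC(=O)CCC[C@@H]1CC[C@@H](C=O)O1 | intermediate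
13 | methyl 4-[(2R,5S)-5-ethynyloxolan-2-yl]butanoate | COC(=O)CCC[C@@H]1CC[C@@H](C#C)O1 | intermediate
14 | deca-1,9-diyne | C#CCCCCCCC#C | starting material
15 | chloro[(E)-dec-1-en-9-yn-1-yl]zirconocene | C#CCCCCCC/C=C/[Zr](Cl)(C1C=CC=C1)C1C=CC=C1 | intermediate (not isolated)
16 | (E)-1-bromodec-1-en-9-yne | Br/C=C/CCCCCCC#C | intermediate
17 | [(1E,9E)-10-bromodeca-1,9-dien-1-yl]chlorozirconocene | Br/C=C/CCCCCC/C=C/[Zr](Cl)(C1C=CC=C1)C1C=CC=C1 | intermediate (not isolated)
18 | (1E,9E)-1-bromo-10-iododeca-1,9-diene | Br/C=C/CCCCCC/C=C/I | intermediate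
19 | Mutafuran C, methyl 4-[(2R,5S)-5-[(3E,11E)-12-bromododeca-3,11-dien-1-yn-1-yl]oxolan-2-yl]butanoate | COC(=O)CCC[C@@H]1CC[C@@H](C#C/C=C/CCCCCC/C=C/Br)O1 | target

**Step count**

Total: 12 steps. Longest linear sequence: 9 steps (steps 1, 2, 3, 5, 6, 7, 8, 9, 12).

**Steps most likely to fail and fallbacks**

Step 5. Catalyst control may be eroded by a mismatched pairing with the resident stereocentre or by formation of the linear ether, and the alkoxide may transfer to the carbonate or ester carbonyl instead of the allyl unit. The fallback sets out from 4, fixes the second stereocentre by reagent-controlled epoxidation and uses an enantiospecific substitution instead of an enantioselective one. Sharpless epoxidation of 4 with Ti(OiPr)4, D-(−)-diethyl tartrate and t-BuOOH should give methyl 4-[(2R,3R)-3-(hydroxymethyl)oxiran-2-yl]butanoate F1. Iodination with I2, PPh3 and imidazole should give methyl 4-[(2R,3S)-3-(iodomethyl)oxiran-2-yl]butanoate F2. Zinc dust in ethanol should open F2 reductively to methyl (5R)-5-hydroxyhept-6-enoate F3, which is acylated at once with Boc2O to methyl (5R)-5-[(tert-butoxycarbonyl)oxy]hept-6-enoate F4 before it can lactonise. Rhodium-catalysed allylic etherification of F4 with copper alkoxide 8 (generated from 7 as in step 5) under RhCl(PPh3)3 and P(OMe)3 in THF is branched-selective and proceeds with net retention, and comes back to the route at 9.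

Step 7. Palladium may move the ring double bond into conjugation with O1 before it is saturated, which would erase a C–O stereocentre, or may cleave an allylic C–O bond and open the ring. The fallback sets out from 10 and separates the two events. Metal-free diimide reduction (2-nitrobenzenesulfonohydrazide, Et3N, CH2Cl2, rt) should saturate only the ring alkene and give methyl 4-[(2R,5S)-5-[(benzyloxy)methyl]oxolan-2-yl]butanoate F5. With no alkene or allylic ether left, hydrogenolysis of the benzyl ether over Pd(OH)2/C under H2 comes back to the route at 11.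

Step 12. Oxidative addition may also occur at the C–Br terminus of 18 or of the product, leading to oligomers, and the copper acetylide may homocouple oxidatively. The fallback sets out from 13 and 16, reverses the polarity of the coupling and needs neither copper nor a second sp2 halide. Bromination of 13 with N-bromosuccinimide and AgNO3 (cat.) in acetone should give methyl 4-[(2R,5S)-5-(bromoethynyl)oxolan-2-yl]butanoate F6. Coupling of F6 with alkenylzirconocene chloride 17 (generated from 16 and Cp2Zr(H)Cl as in step 11), catalysed by Pd(PPh3)4 with ZnCl2 in THF, should insert zerovalent palladium into the alkynyl C–Br bond in preference to the vinyl C–Br bond and comes back to the route at 19.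

**Further compounds**

F1 | step 5 | methyl 4-[(2R,3R)-3-(hydroxymethyl)oxiran-2-yl]butanoate | COC(=O)CCC[C@H]1O[C@@H]1CO
F2 | step 5 | methyl 4-[(2R,3S)-3-(iodomethyl)oxiran-2-yl]butanoate | COC(=O)CCC[C@H]1O[C@@H]1CI
F3 | step 5 | methyl (5R)-5-hydroxyhept-6-enoate | COC(=O)CCC[C@@H](O)C=C
F4 | step 5 | methyl (5R)-5-[(tert-butoxycarbonyl)oxy]hept-6-enoate | COC(=O)CCC[C@@H](OC(=O)OC(C)(C)C)C=C
F5 | step 7 | methyl 4-[(2R,5S)-5-[(benzyloxy)methyl]oxolan-2-yl]butanoate | COC(=O)CCC[C@@H]1CC[C@@H](COCc2ccccc2)O1
F6 | step 12 | methyl 4-[(2R,5S)-5-(bromoethynyl)oxolan-2-yl]butanoate | COC(=O)CCC[C@@H]1CC[C@@H](C#CBr)O1
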